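- The nucleophile of the maple flask is charged below the electrophile, which makes it the limiting reagent if each nucleophile spends one electrophile, so conversion stops at 90.0 %: this is the ceiling, the nucleophile charge as a fraction of the electrophile charge.

all flasks: electrophile 0.19 M; nucleophile 0.171 M
- maple: the very flask that is asked about, followed so far
- flask: time 1.0 h

maple run (percent of the electrophile charged)

| time / min | electrophile / % | target / % |
|---|---|---|
| 3.00 | 49 | 52 |
| 6.00 | 34 | 67 |
| 10.0 | 27 | 74 |
| 12.0 | 24 | 77 |

(readings scatter by 2 percentage points)

- what was read earlier has a scatter of 2 percentage points, one standard deviation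
- the earlier runs do not show how much of nucleophile is bound; that part of a forecast is a guess

- part of the electrophile that has reacted at 1.0 h
- share of the unused nucleophile that is free and not bound as protonated nucleophile, at 1.0 h

- In fractions of the electrophile charge, the electrophile left then stays 10.0 % above the nucleophile left, bound or not.
- For a one-to-one step with a constant rate coefficient, the ratio of electrophile left to nucleophile left grows by a steady fraction each minute, and that fractional rate is the thing to freeze.
- This ratio starts at 1.11, and the reading at 12.0 min puts it at 1.71, so it grows at 0.0361 min⁻¹.
- Frozen to 1.0 h, that rate carries the ratio to 9.71, and my reckoning then has 88.9 % reacted.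
- The weak link is one reading with a scatter of 2 percentage points, but the reading at 6.00 min gives 0.0405 min⁻¹ and 89.1 % reacted.
- The forecast, a little lower than my reckoning, is 87 % (82 % to 90 %) reacted and 78 % (35 % to 98 %) free, and of the second it says: “Free share is mostly a guess”.
- The flask gives 89.2 % reacted, 0.8 points under the ceiling, and 30.3 % free, 48 points below the forecast.

    electrophile + nucleophile → acid set free + target (k = 0.124 M⁻¹ s⁻¹)
    nucleophile + acid set free ⇌ protonated nucleophile, settled at all times (K = 443 M⁻¹)
    nucleophile → decomposition product (k = 5.18 × 10⁻⁷ s⁻¹)
    acid set free → by-product carried off (k = 4.58 × 10⁻⁴ s⁻¹)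
    crystals ⇌ acid set free, rate k5*(cs5 - [acid set free]) while solid is left; crystals form when [acid set free] > cs5 (solubility = 5.20 mM, k = 0.116 s⁻¹)

- At 1.00 h, the target-making step gives the nucleophile of the flask a half-life of 0.076 h, far shorter than the 3.4 h it gives the electrophile, and the flask then holds 0.27 % of its nucleophile charge and 11 % of its electrophile charge. The flask stands at 90.0 % reacted at 10.0 h, while a neighbour flask charged with 0.068 M of nucleophile has a ceiling of 35.8 % and 35.8 % reacted at 1.0 h.

The readings were generated by integration on assumed constants, and the scatter is random.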